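**Strategy.** The synthesis rests on the C6–C8'' biaryl bond between ring A of the (S)-flavanone and ring A of the flavone, a bond crowded by four ortho oxygen substituents. The plan uses the hydroxyl oxygens O7 and O7'', which lie ortho to that bond on either side: tied together through a diisopropylsilylene group, they turn the union into a ring closure. One operation, a palladium/distannane reductive coupling of two aryl iodides, makes the C6–C8'' bond and a seven-membered dioxasilepine ring. Its precursor is the O7–Si(iPr)2–O7'' bis-ether of (S)-4'-O-benzyl-6-iodonaringenin and 5,4'-di-O-benzyl-8-iodoapigenin.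

Key step: step 10

**Assumptions and remarks**
- Assumption: the target defines no configuration for the C6–C8'' axis; it is treated as undefined and is not controlled. Only C2 (S) is controlled.
- Locants: flavanone unit unprimed (its aryl ring primed), flavone unit double-primed (its aryl ring triple-primed). The separate flavones 7–11 carry ordinary apigenin locants.
- The structures of the key-step precursor 14 and product 16 were checked atom by atom and needed no correction: iodine on C6 and C8'', silicon on O7 and O7'', free chelated 5-OH, benzyl on O4', O5'' and O4''', S at C2.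
- Direct benzylation of apigenin etherifies O7 and O4' first and the chelated O5 last, the reverse of what 14 needs. O7 is therefore masked as an allyl ether before benzylation.
- Each iodination site is set by the state of the neighbouring 5-oxygen: free 5-OH with O7 silylated directs to C6 (flavanone); 5-O-benzyl directs to C8 (flavone).

**Route**

Step 1
Reactants: 1 5,7-dihydroxychromone
Product: 2 5-hydroxy-7-(triisopropylsilyloxy)chromone
Conditions: TIPSCl (1.1 equiv), imidazole (2.2 equiv), DMF, 0 °C to rt
Reagents that add atoms: chlorotriisopropylsilane, CC(C)[Si](Cl)(C(C)C)C(C)C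
Why: Phenol silylation in which the 5-OH, locked in a hydrogen bond to the C4 carbonyl, stays unreacted, so only the acidic 7-OH is silylated.

Step 2
Reactants: 2 5-hydroxy-7-(triisopropylsilyloxy)chromone; 3 4-(benzyloxy)phenylboronic acid
Product: 4 (S)-4'-O-benzyl-7-O-(triisopropylsilyl)naringenin
Conditions: 3 (2 equiv), Pd(OCOCF3)2 (5 mol%), (R)-t-BuPyOx [(R)-4-tert-butyl-2-(pyridin-2-yl)-4,5-dihydrooxazole, 6 mol%], NH4PF6 (30 mol%), H2O (5 equiv), ClCH2CH2Cl, 60 °C
Reagents that add atoms: none
Why: Palladium-catalysed asymmetric conjugate addition of an arylboronic acid to a chromone (aryl transfer from boron to a cationic divalent palladium pyridine-oxazoline complex, enantiodetermining insertion of C2=C3, protonolysis of the enolate), in which the tert-butyl group of the (R)-ligand blocks one face so that the aryl group should enter to give 2S, while the weakly acidic medium does not open the flavanone ring.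

Step 3
Reactants: 4 (S)-4'-O-benzyl-7-O-(triisopropylsilyl)naringenin
Product: 5 (S)-4'-O-benzyl-6-iodo-7-O-(triisopropylsilyl)naringenin
Conditions: NIS (1.05 equiv), DMF, 0 °C to rt, dark
Reagents that add atoms: N-iodosuccinimide, O=C1CCC(=O)N1I
Why: Electrophilic aromatic iodination under neutral conditions, in which the free chelated 5-OH (O7 being silylated) is the strongest donor on ring A and should direct iodine to its ortho position C6, the outcome established for 5-hydroxy-7-alkoxy flavonoids.

Step 4
Reactants: 5 (S)-4'-O-benzyl-6-iodo-7-O-(triisopropylsilyl)naringenin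
Product: 6 (S)-4'-O-benzyl-6-iodonaringenin
Conditions: HF·pyridine, THF, 0 °C to rt
Reagents that add atoms: none
Why: Fluoride cleavage of an aryl silyl ether in a non-basic medium, which should leave the aryl iodide, the benzyl ether and the C2 centre untouched.

Step 5
Reactants: 7 apigenin
Product: 8 7-O-allylapigenin
Conditions: allyl bromide (1.1 equiv), K2CO3 (1.1 equiv), DMF, rt
Reagents that add atoms: allyl bromide, C=CCBr
Why: Williamson ether synthesis in which the 7-OH, the most acidic phenol of apigenin, is alkylated in preference to the 4'-OH by one equivalent of base and halide, while the chelated 5-OH does not react.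

Step 6
Reactants: 8 7-O-allylapigenin
Product: 9 7-O-allyl-5,4'-di-O-benzylapigenin
Conditions: BnBr (3 equiv), K2CO3 (4 equiv), n-Bu4NI (cat.), DMF, 70 °C
Reagents that add atoms: benzyl bromide, BrCc1ccccc1
Why: Williamson ether synthesis under forcing conditions (excess halide, heat, iodide catalysis), which should benzylate O4' and the sluggish chelated O5 while the allyl ether is inert.

Step 7
Reactants: 9 7-O-allyl-5,4'-di-O-benzylapigenin
Product: 10 5,4'-di-O-benzylapigenin
Conditions: Pd(PPh3)4 (2 mol%), morpholine (5 equiv), THF, rt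
Reagents that add atoms: none
Why: Tsuji–Trost deallylation, in which zerovalent palladium ionises the aryl allyl ether (the 7-phenoxide is a good leaving group) and morpholine traps the allyl fragment, benzyl ethers being untouched.

Step 8
Reactants: 10 5,4'-di-O-benzylapigenin
Product: 11 5,4'-di-O-benzyl-8-iodoapigenin
Conditions: NIS (1.05 equiv), DMF, 0 °C to rt, dark
Reagents that add atoms: N-iodosuccinimide, O=C1CCC(=O)N1I
Why: Electrophilic aromatic iodination ortho to the free 7-OH, in which C6 is squeezed between OBn and OH whereas C8 lies next to the tied-back ring oxygen, in line with the C8 selectivity known for 5-O-alkylated 5,7-dioxygenated flavones.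

Step 9
Reactants: 11 5,4'-di-O-benzyl-8-iodoapigenin; 12 dichlorodiisopropylsilane; 6 (S)-4'-O-benzyl-6-iodonaringenin
Product: 14 diisopropylsilylene-bridged diiodide (O7 of 6 joined to O7'' of 11 through Si(iPr)2), via chlorosilyl ether 13 (not isolated)
Conditions: (a) 12 (4 equiv), Et3N (1.5 equiv), CH2Cl2, 0 °C to rt, then excess 12 removed under high vacuum; (b) 6 (0.9 equiv), imidazole (2.5 equiv), DMF, rt; rapid filtration through Et3N-deactivated silica
Reagents that add atoms: none
Why: Stepwise nucleophilic substitution at silicon, in which excess dichlorosilane gives only the mono-aryloxy chlorosilane from the single free OH of 11 and the acidic 7-OH of 6 then displaces the second chloride, while the chelated 5-OH (flanked by iodine and the carbonyl) stays free and the mild base spares C2.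

Step 10
Reactants: 14 diisopropylsilylene-bridged diiodide
Product: 16 silylene-bridged biflavonoid (O7,O7''-diisopropylsilylene derivative of tribenzyl ether 17), via aryl stannane 15 (not isolated)
Conditions: Pd(PPh3)4 (10 mol%), Me3SnSnMe3 (1.2 equiv), degassed 1,4-dioxane, 100 °C
Reagents that add atoms: none
Why: Proposed new method: zerovalent palladium should add to the C8''–I bond (the more electron-poor of the two), Me3SnSnMe3 should convert the arylpalladium iodide into aryl stannane 15 and regenerate the catalyst, and addition to the C6–I bond should be followed by transfer of the stannylated aryl group to palladium within the same molecule and by C–C reductive elimination. The closest known reaction type is the Stille–Kelly cyclisation of two aryl halides joined by a carbon or ester tether; the new element is the diaryloxysilane tether. The one ring formed, the seven-membered dibenzo-1,3,2-dioxasilepine, is closed by making the C6–C8'' aryl–aryl bond when an eight-membered diarylpalladium ring expels palladium. No stereocentre is created, the neutral medium leaves C2 alone, and the biaryl axis is not controlled. The step needs site selectivity and cross- rather than homo-coupling: the positions of the two iodine atoms fix C6 and C8'', and the O7–Si–O7'' bridge holds exactly these two carbons together, so the fourfold ortho-substituted union becomes intramolecular. Because both coupling carbons start as aryl iodides, a crowded aryl boron reagent prone to protodeboronation is avoided.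

Step 11
Reactants: 16 silylene-bridged biflavonoid
Product: 17 4'-O,5''-O,4'''-O-tribenzyl ether of the target
Conditions: HF·pyridine, THF, 0 °C
Reagents that add atoms: none
Why: Fluoride cleavage of both Si–O bonds (strong Si–F bond, phenoxide leaving groups) in a non-basic medium that should not touch the flavanone or the benzyl ethers.

Step 12
Reactants: 17 4'-O,5''-O,4'''-O-tribenzyl ether of the target
Product: 18 target, (2S)-naringenin-(6→8'')-apigenin
Conditions: H2 (1 atm), 10% Pd/C, THF–MeOH, rt, stopped at full debenzylation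
Reagents that add atoms: none
Why: Catalytic hydrogenolysis of three aryl benzyl ethers at atmospheric pressure, under which the flavone C2''=C3'' bond, both carbonyl groups and the benzylic C2–O1 bond of the flavanone should survive.

**Compound list**

1 | 5,7-dihydroxychromone | O=c1ccoc2cc(O)cc(O)c12 | starting material
2 | 5-hydroxy-7-(triisopropylsilyloxy)chromone | O=c1ccoc2cc(O[Si](C(C)C)(C(C)C)C(C)C)cc(O)c12 | intermediate
3 | 4-(benzyloxy)phenylboronic acid | OB(O)c1ccc(OCc2ccccc2)cc1 | starting material
4 | (S)-4'-O-benzyl-7-O-(triisopropylsilyl)naringenin | O=C1C[C@@H](c2ccc(OCc3ccccc3)cc2)Oc2cc(O[Si](C(C)C)(C(C)C)C(C)C)cc(O)c21 | intermediate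
5 | (S)-4'-O-benzyl-6-iodo-7-O-(triisopropylsilyl)naringenin | O=C1C[C@@H](c2ccc(OCc3ccccc3)cc2)Oc2cc(O[Si](C(C)C)(C(C)C)C(C)C)c(I)c(O)c21 | intermediate
6 | (S)-4'-O-benzyl-6-iodonaringenin | O=C1C[C@@H](c2ccc(OCc3ccccc3)cc2)Oc2cc(O)c(I)c(O)c21 | intermediate
7 | apigenin | O=c1cc(-c2ccc(O)cc2)oc2cc(O)cc(O)c12 | starting material
8 | 7-O-allylapigenin | O=c1cc(-c2ccc(O)cc2)oc2cc(OCC=C)cc(O)c12 | intermediate
9 | 7-O-allyl-5,4'-di-O-benzylapigenin | O=c1cc(-c2ccc(OCc3ccccc3)cc2)oc2cc(OCC=C)cc(OCc3ccccc3)c12 | intermediate
10 | 5,4'-di-O-benzylapigenin (free 7-OH) | O=c1cc(-c2ccc(OCc3ccccc3)cc2)oc2cc(O)cc(OCc3ccccc3)c12 | intermediate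
11 | 5,4'-di-O-benzyl-8-iodoapigenin | O=c1cc(-c2ccc(OCc3ccccc3)cc2)oc2c(I)c(O)cc(OCc3ccccc3)c12 | intermediate
12 | dichlorodiisopropylsilane | CC(C)[Si](Cl)(Cl)C(C)C | starting material
13 | 7-O-[chloro(diisopropyl)silyl] ether of 11 (not isolated) | O=c1cc(-c2ccc(OCc3ccccc3)cc2)oc2c(I)c(O[Si](Cl)(C(C)C)C(C)C)cc(OCc3ccccc3)c12 | intermediate
14 | diisopropylsilylene bis-ether joining O7 of (S)-4'-O-benzyl-6-iodonaringenin to O7'' of 5'',4'''-di-O-benzyl-8''-iodoapigenin | O=C1C[C@@H](c2ccc(OCc3ccccc3)cc2)Oc2cc(O[Si](C(C)C)(C(C)C)Oc3cc(OCc4ccccc4)c4c(=O)cc(-c5ccc(OCc6ccccc6)cc5)oc4c3I)c(I)c(O)c21 | intermediate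
15 | 8''-trimethylstannyl 6-iodo analogue of 14 (not isolated) | O=C1C[C@@H](c2ccc(OCc3ccccc3)cc2)Oc2cc(O[Si](C(C)C)(C(C)C)Oc3cc(OCc4ccccc4)c4c(=O)cc(-c5ccc(OCc6ccccc6)cc5)oc4c3[Sn](C)(C)C)c(I)c(O)c21 | intermediate
16 | O7,O7''-diisopropylsilylene-bridged 4',5'',4'''-tribenzyl ether of the target (dibenzo-1,3,2-dioxasilepine) | O=C1C[C@@H](c2ccc(OCc3ccccc3)cc2)Oc2cc3O[Si](C(C)C)(C(C)C)Oc4cc(OCc5ccccc5)c5c(=O)cc(-c6ccc(OCc7ccccc7)cc6)oc5c4-c3c(O)c21 | intermediate
17 | 4'-O,5''-O,4'''-O-tribenzyl ether of the target | O=C1C[C@@H](c2ccc(OCc3ccccc3)cc2)Oc2cc(O)c(-c3c(O)cc(OCc4ccccc4)c4c(=O)cc(-c5ccc(OCc6ccccc6)cc5)oc34)c(O)c21 | intermediate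
18 | (2S)-naringenin-(6→8'')-apigenin | O=C1C[C@@H](c2ccc(O)cc2)Oc2cc(O)c(-c3c(O)cc(O)c4c(=O)cc(-c5ccc(O)cc5)oc34)c(O)c21 | target

**Step count**

Total: 12 steps. Longest linear sequence: 8 steps (steps 1–4 or 5–8, then 9–12).

**Steps most likely to fail**

1. Step 10 (proposed new method). The reductive coupling may stall after the first stannylation, may replace a C–I bond by C–H, or may lose the silicon bridge to the Lewis-acidic tin iodide before the ring closes. The fallback is untethered, uses known chemistry, sets out from 1 and 11 and comes back at 18. Chromone 1 would be benzylated at O7 (BnBr, K2CO3, acetone) to 7-(benzyloxy)-5-hydroxychromone F1 and iodinated at C6 (NIS, DMF) to 7-(benzyloxy)-5-hydroxy-6-iodochromone F2. Flavone 11 would be benzylated at O7 to 5,7,4'-tri-O-benzyl-8-iodoapigenin F3 and borylated (pinacolborane, Et3N, PdCl2(MeCN)2, SPhos, dioxane) to the 8-pinacolboronate F4. Suzuki–Miyaura coupling of F2 with F4 (Pd(OAc)2, SPhos, K3PO4, toluene–H2O) would give the chromone–flavone biaryl F5 before any stereocentre exists, so the base can do no harm. The conjugate addition of step 2 (3, Pd(OCOCF3)2, (R)-t-BuPyOx) would then set C2 and give the pentabenzyl ether F6, and hydrogenolysis (H2, Pd/C) would give 18.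

2. Step 2. Turnover may be slow because the electron-rich, chelating 5-hydroxy-4-pyranone binds the cationic palladium, or the facial selectivity may be insufficient. The fallback sets out from 2 and 3 and comes back at 4, by racemic addition and resolution. The addition with an achiral ligand (Pd(OCOCF3)2, 2,2'-bipyridine) would give the racemic flavanone F7. Asymmetric transfer hydrogenation under kinetic resolution (RuCl(p-cymene)[(R,R)-TsDPEN], HCO2H/Et3N, EtOAc) would follow; by the usual aryl ketone model this catalyst forms the 4R alcohol. It should therefore reduce the 2R ketone to the cis-(2R,4R)-flavan-4-ol F8 and leave 4, which is separated by chromatography.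

3. Step 3. Site selectivity may be lost (iodination at C8, or at both C6 and C8), because the ring oxygen O1 of a flavanone is a stronger donor than that of a flavone. The fallback sets out from 2 and comes back at 5 with the order of events reversed. Chromone 2, whose ring A behaves like that of a flavone, would be iodinated first (NIS, DMF) to 5-hydroxy-6-iodo-7-(triisopropylsilyloxy)chromone F9. Conjugate addition of 3 under the conditions of step 2 would then give 5 directly; the catalyst stays divalent palladium, which should not engage the hindered, electron-rich C–I bond.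

**Further compounds**

F1 | step 10 | 7-(benzyloxy)-5-hydroxychromone | O=c1ccoc2cc(OCc3ccccc3)cc(O)c12
F2 | step 10 | 7-(benzyloxy)-5-hydroxy-6-iodochromone | O=c1ccoc2cc(OCc3ccccc3)c(I)c(O)c12
F3 | step 10 | 5,7,4'-tri-O-benzyl-8-iodoapigenin | O=c1cc(-c2ccc(OCc3ccccc3)cc2)oc2c(I)c(OCc3ccccc3)cc(OCc3ccccc3)c12
F4 | step 10 | 5,7,4'-tri-O-benzylapigenin-8-boronic acid pinacol ester | O=c1cc(-c2ccc(OCc3ccccc3)cc2)oc2c(B3OC(C)(C)C(C)(C)O3)c(OCc3ccccc3)cc(OCc3ccccc3)c12
F5 | step 10 | 7-(benzyloxy)-5-hydroxy-6-(5,7,4'-tri-O-benzylapigenin-8-yl)chromone | O=c1ccoc2cc(OCc3ccccc3)c(-c3c(OCc4ccccc4)cc(OCc4ccccc4)c4c(=O)cc(-c5ccc(OCc6ccccc6)cc5)oc34)c(O)c12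
F6 | step 10 | 7-O,4'-O,5''-O,7''-O,4'''-O-pentabenzyl ether of the target | O=C1C[C@@H](c2ccc(OCc3ccccc3)cc2)Oc2cc(OCc3ccccc3)c(-c3c(OCc4ccccc4)cc(OCc4ccccc4)c4c(=O)cc(-c5ccc(OCc6ccccc6)cc5)oc34)c(O)c21
F7 | step 2 | racemic 4'-O-benzyl-7-O-(triisopropylsilyl)naringenin | O=C1CC(c2ccc(OCc3ccccc3)cc2)Oc2cc(O[Si](C(C)C)(C(C)C)C(C)C)cc(O)c21
F8 | step 2 | (2R,4R)-2-(4-benzyloxyphenyl)-7-(triisopropylsilyloxy)chromane-4,5-diol | O[C@@H]1C[C@H](c2ccc(OCc3ccccc3)cc2)Oc2cc(O[Si](C(C)C)(C(C)C)C(C)C)cc(O)c21
F9 | step 3 | 5-hydroxy-6-iodo-7-(triisopropylsilyloxy)chromone | O=c1ccoc2cc(O[Si](C(C)C)(C(C)C)C(C)C)c(I)c(O)c12
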